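Ring C is cut at C2–C3 and C4–C4a: C3/C4 leave as a ketene acetal, and what remains is an open O-aryl O-pivaloyl acetal in which O1 already links ring A to the benzylic carbon C2. The feature used is that C2 is an acetal-level carbon flanked, through O1, by the phloroglucinol-type ring A, whose C4a (ortho to O1, ortho/para to O5 and O7) is a strong π-nucleophile. Ionisation gives an O-aryl oxocarbenium ion (C2=O1–C8a=C4a); ketene diethyl acetal adds at C2 under chiral-anion control and the new carbenium ion is trapped by C4a, closing the pyranone. Both side-chain stereocentres come from (S)-β-methyl-γ-butyrolactone by trans-alkylation.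

Key step: step 9

Remark: enantiopure (4S)-4-methyloxolan-2-one is taken as purchasable, and the enantiomer of the chiral acid in step 9 that leads to 2S is to be assigned in a model reaction.

Step 1
Reactants: 1 (4S)-4-methyloxolan-2-one; 2 1-bromo-3-methylbut-2-ene (prenyl bromide)
Product: 4 (3S,4S)-4-methyl-3-(3-methylbut-2-en-1-yl)oxolan-2-one, via lithium enolate 3 (not isolated)
Conditions: LDA, THF, −78 °C; then 2, DMPU, −78 → −30 °C
Reagents that add atoms: none
Why: Alkylation of the kinetic lactone enolate, in which prenyl bromide approaches the face anti to the C4 methyl group, so the new C3 centre should form trans to it (3S,4S), as is usual for β-substituted γ-butyrolactones.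

Step 2
Reactants: 5 benzene-1,3,5-triol (phloroglucinol)
Product: 6 1,3,5-tris(methoxymethoxy)benzene
Conditions: NaH, DMF, 0 °C; MOMCl, 0 °C → rt
Reagents that add atoms: chloromethyl methyl ether (MOMCl), COCCl
Why: Williamson etherification of the three phenoxides with a hard α-chloro ether should give the tris-acetal, whose oxygen atoms later direct lithiation and activate ring A.

Step 3
Reactants: 6 1,3,5-tris(methoxymethoxy)benzene; 4 (3S,4S)-4-methyl-3-(3-methylbut-2-en-1-yl)oxolan-2-one
Product: 8 (2S,3S)-4-hydroxy-3-methyl-2-(3-methylbut-2-en-1-yl)-1-[2,4,6-tris(methoxymethoxy)phenyl]butan-1-one, via aryllithium 7 (not isolated)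
Conditions: n-BuLi, TMEDA, THF, 0 °C; CeCl3, −78 °C; then 4, −78 → −30 °C; aq. NH4Cl
Reagents that add atoms: none
Why: Directed ortho-metalation between two MOM-oxy groups gives 7, whose weakly basic cerium derivative should add once to the lactone carbonyl with ring opening (nucleophilic acyl substitution), the two ortho substituents blocking a second addition and no stereocentre being touched.

Step 4
Reactants: 8 (2S,3S)-4-hydroxy-3-methyl-2-(3-methylbut-2-en-1-yl)-1-[2,4,6-tris(methoxymethoxy)phenyl]butan-1-one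
Product: 9 (2S,3S)-4-{[tert-butyl(dimethyl)silyl]oxy}-3-methyl-2-(3-methylbut-2-en-1-yl)-1-[2,4,6-tris(methoxymethoxy)phenyl]butan-1-one
Conditions: TBSCl, imidazole, CH2Cl2, 0 °C → rt
Reagents that add atoms: tert-butyldimethylsilyl chloride (TBSCl), CC(C)(C)[Si](C)(C)Cl
Why: Imidazole-promoted silylation of the primary alcohol, which also locks the open-chain ketone form.

Step 5
Reactants: 9 (2S,3S)-4-{[tert-butyl(dimethyl)silyl]oxy}-3-methyl-2-(3-methylbut-2-en-1-yl)-1-[2,4,6-tris(methoxymethoxy)phenyl]butan-1-one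
Product: 10 (2S,3S)-4-{[tert-butyl(dimethyl)silyl]oxy}-1-[2-hydroxy-4,6-bis(methoxymethoxy)phenyl]-3-methyl-2-(3-methylbut-2-en-1-yl)butan-1-one
Conditions: MgBr2·OEt2, Et2O/toluene, 0 °C → rt; H2O
Reagents that add atoms: none
Why: Chelation-controlled Lewis-acid ether cleavage, in which magnesium held between the ketone oxygen and an ortho acetal oxygen should cleave only one MOM group next to the carbonyl, the chelated magnesium phenoxide then protecting the second ortho group while the para MOM group and the silyl ether are never chelated.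

Step 6
Reactants: 10 (2S,3S)-4-{[tert-butyl(dimethyl)silyl]oxy}-1-[2-hydroxy-4,6-bis(methoxymethoxy)phenyl]-3-methyl-2-(3-methylbut-2-en-1-yl)butan-1-one
Product: 13 2-{(2R)-2-[(2S)-1-{[tert-butyl(dimethyl)silyl]oxy}propan-2-yl]-5-methylhex-4-en-1-yl}-3,5-bis(methoxymethoxy)phenol, via aryl ethyl carbonate 11 (not isolated), via ortho-quinone methide 12 (not isolated)
Conditions: ClCO2Et, Et3N, THF, 0 °C; then NaBH4, THF/H2O, 0 °C → rt
Reagents that add atoms: none
Why: Reductive deoxygenation of an ortho-acyl phenol through its carbonate, in which hydride reduces the ketone, the alkoxide takes over the carbonate, 1,4-elimination gives 12 and a second hydride adds to its exocyclic carbon faster than it can tautomerise, so the adjacent stereocentre should be kept and the phenol that becomes O1 is set free.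

Step 7
Reactants: 14 2,4-dihydroxybenzaldehyde
Product: 15 2,4-bis{[tert-butyl(dimethyl)silyl]oxy}benzaldehyde
Conditions: TBSCl, imidazole, DMF, rt
Reagents that add atoms: tert-butyldimethylsilyl chloride (TBSCl), CC(C)(C)[Si](C)(C)Cl
Why: Imidazole-promoted silylation of both phenols, which keeps O2' and O4' electron-donating but too hindered to act as nucleophiles in step 9.

Step 8
Reactants: 13 2-{(2R)-2-[(2S)-1-{[tert-butyl(dimethyl)silyl]oxy}propan-2-yl]-5-methylhex-4-en-1-yl}-3,5-bis(methoxymethoxy)phenol; 15 2,4-bis{[tert-butyl(dimethyl)silyl]oxy}benzaldehyde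
Product: 18 (2,4-bis{[tert-butyl(dimethyl)silyl]oxy}phenyl)(aryloxy)methyl 2,2-dimethylpropanoate (aryloxy = the phenoxy residue of 13; both acetal epimers), via α-chloro pivalate 16 (not isolated), via sodium phenoxide 17 (not isolated)
Conditions: 15, PivCl, ZnCl2 (cat.), CH2Cl2, 0 °C; separately 13, NaH, THF, 0 °C; combine at −40 → 0 °C
Reagents that add atoms: pivaloyl chloride, CC(C)(C)C(=O)Cl
Why: ZnCl2-catalysed addition of an acyl chloride to an aldehyde gives the α-chloroalkyl ester 16, a hard electrophile that should alkylate phenoxide 17 at oxygen as in the formation of pivaloyloxymethyl ethers (the hindered pivaloyl carbonyl resists acyl transfer), and the acetal carbon needs no control because it becomes planar in step 9.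

Step 9
Reactants: 18 the O-aryl O-pivaloyl acetal; 19 1,1-diethoxyethene (ketene diethyl acetal)
Product: 23 (2S)-2-(2,4-bis{[tert-butyl(dimethyl)silyl]oxy}phenyl)-8-{(2R)-2-[(2S)-1-{[tert-butyl(dimethyl)silyl]oxy}propan-2-yl]-5-methylhex-4-en-1-yl}-5,7-bis(methoxymethoxy)-2,3-dihydro-4H-chromen-4-one, via oxocarbenium ion 20 (not isolated), via diethoxycarbenium adduct 21 (not isolated), via diethyl ketal 22 (not isolated)
Conditions: chiral imidodiphosphorimidate acid [two 3,3'-bis(3,5-bis(trifluoromethyl)phenyl)-BINOL units, both phosphorus atoms N-triflyl] (5 mol %), 19 (3 equiv, slow addition), toluene/CH2Cl2, −78 → −40 °C; then aq. oxalic acid, THF, 0 °C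
Reagents that add atoms: water, O
Why: Proposed new method: the confined chiral acid (directly, or through the 1,1-diethoxyethyl cation it forms with 19) takes the pivalate from 18 and leaves the O-aryl oxocarbenium ion 20 paired with its chiral anion; the CH2 end of 19 adds to C2 (bond C2–C3), the diethoxycarbenium ion 21 is attacked by C4a of ring A (bond C4–C4a), and loss of the arene proton returns the acid while excess 19 takes up the pivalic acid. The closest known reactions are the Lewis-acid oxa-Povarov annulation of O-aryl oxocarbenium ions with alkenes (oxygen analogue of the Povarov reaction) and chiral-anion-controlled Mukaiyama-type additions of silyl ketene acetals to oxocarbenium ions generated from acyloxy acetals; new are the ketene O,O-acetal as two-carbon partner, which leaves C4 at the ketone level, and anion control over an acyclic O-aryl cation. Ring C closes by an intramolecular Friedel–Crafts alkylation, 6-exo-trig at the carbenium carbon with the C4a=C8a bond of ring A inside the new ring. C2, the only new stereocentre, is fixed in the first C–C bond formation by the chiral counter-anion, which covers one face of the planar cation; the side-chain centres are too far away to steer or to interfere. The step needs ionisation toward the O-aryl cation (loss of carboxylate leaves a far better stabilised cation than loss of the ring A phenol would), C-attack by 19 before any arene or the prenyl alkene (19 is by orders of magnitude the strongest π-nucleophile present) and closure on ring A alone (C4a is the one free position ortho to O1 and is activated by O5 and O7, whereas C6' of ring B is meta to both silyloxy groups).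

Step 10
Reactants: 23 the protected flavanone
Product: 24 (2S)-2-(2,4-dihydroxyphenyl)-5,7-dihydroxy-8-{(2R)-2-[(2S)-1-hydroxypropan-2-yl]-5-methylhex-4-en-1-yl}-2,3-dihydro-4H-chromen-4-one (CNP0262638.1)
Conditions: 3 M aq. HCl, MeOH/THF, 40 °C
Reagents that add atoms: none
Why: Acid-catalysed solvolysis should cleave the two aryl MOM acetals and the three silyl ethers in one operation under non-basic conditions that do not open the flavanone ring through the chalcone, so C2 should be kept, and that prenyl-type side chains normally tolerate.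

Compound list
1 | (4S)-4-methyloxolan-2-one [(S)-β-methyl-γ-butyrolactone] | C[C@H]1CC(=O)OC1 | starting material
2 | 1-bromo-3-methylbut-2-ene (prenyl bromide) | CC(C)=CCBr | starting material
3 | lithium enolate of 1 | C[C@@H]1COC(O[Li])=C1 | intermediate
4 | (3S,4S)-4-methyl-3-(3-methylbut-2-en-1-yl)oxolan-2-one | CC(C)=CC[C@@H]1C(=O)OC[C@H]1C | intermediate
5 | benzene-1,3,5-triol (phloroglucinol) | Oc1cc(O)cc(O)c1 | starting material
6 | 1,3,5-tris(methoxymethoxy)benzene | COCOc1cc(OCOC)cc(OCOC)c1 | intermediate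
7 | [2,4,6-tris(methoxymethoxy)phenyl]lithium | [Li]c1c(OCOC)cc(OCOC)cc1OCOC | intermediate
8 | (2S,3S)-4-hydroxy-3-methyl-2-(3-methylbut-2-en-1-yl)-1-[2,4,6-tris(methoxymethoxy)phenyl]butan-1-one | CC(C)=CC[C@H](C(=O)c1c(OCOC)cc(OCOC)cc1OCOC)[C@H](C)CO | intermediate
9 | (2S,3S)-4-{[tert-butyl(dimethyl)silyl]oxy}-3-methyl-2-(3-methylbut-2-en-1-yl)-1-[2,4,6-tris(methoxymethoxy)phenyl]butan-1-one | CC(C)=CC[C@H](C(=O)c1c(OCOC)cc(OCOC)cc1OCOC)[C@H](C)CO[Si](C)(C)C(C)(C)C | intermediate
10 | (2S,3S)-4-{[tert-butyl(dimethyl)silyl]oxy}-1-[2-hydroxy-4,6-bis(methoxymethoxy)phenyl]-3-methyl-2-(3-methylbut-2-en-1-yl)butan-1-one | CC(C)=CC[C@H](C(=O)c1c(O)cc(OCOC)cc1OCOC)[C@H](C)CO[Si](C)(C)C(C)(C)C | intermediate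
11 | ethyl carbonate of the phenol of 10 (side chain as in 10) | CC(C)=CC[C@H](C(=O)c1c(OC(=O)OCC)cc(OCOC)cc1OCOC)[C@H](C)CO[Si](C)(C)C(C)(C)C | intermediate
12 | ortho-quinone methide: 3,5-bis(methoxymethoxy)cyclohexa-2,4-dien-1-one carrying at C6 the exocyclic alkylidene =CH–CH(prenyl)–CH(CH3)–CH2OTBS (side-chain centres as in 10) | O=C1C=C(OCOC)C=C(OCOC)C1=C[C@@H](CC=C(C)C)[C@H](C)CO[Si](C)(C)C(C)(C)C | intermediate
13 | 2-{(2R)-2-[(2S)-1-{[tert-butyl(dimethyl)silyl]oxy}propan-2-yl]-5-methylhex-4-en-1-yl}-3,5-bis(methoxymethoxy)phenol | CC(C)=CC[C@H](Cc1c(O)cc(OCOC)cc1OCOC)[C@H](C)CO[Si](C)(C)C(C)(C)C | intermediate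
14 | 2,4-dihydroxybenzaldehyde | O=Cc1ccc(O)cc1O | starting material
15 | 2,4-bis{[tert-butyl(dimethyl)silyl]oxy}benzaldehyde | O=Cc1ccc(O[Si](C)(C)C(C)(C)C)cc1O[Si](C)(C)C(C)(C)C | intermediate
16 | chloro(2,4-bis{[tert-butyl(dimethyl)silyl]oxy}phenyl)methyl 2,2-dimethylpropanoate (racemic) | CC(C)(C)C(=O)OC(Cl)c1ccc(O[Si](C)(C)C(C)(C)C)cc1O[Si](C)(C)C(C)(C)C | intermediate
17 | sodium phenoxide of 13 | CC(C)=CC[C@H](Cc1c([O-])cc(OCOC)cc1OCOC)[C@H](C)CO[Si](C)(C)C(C)(C)C.[Na+] | intermediate
18 | O-aryl O-pivaloyl acetal: (2,4-bis{[tert-butyl(dimethyl)silyl]oxy}phenyl)(aryloxy)methyl 2,2-dimethylpropanoate, aryloxy = phenoxy residue of 13, both acetal epimers | CC(C)=CC[C@H](Cc1c(OC(OC(=O)C(C)(C)C)c2ccc(O[Si](C)(C)C(C)(C)C)cc2O[Si](C)(C)C(C)(C)C)cc(OCOC)cc1OCOC)[C@H](C)CO[Si](C)(C)C(C)(C)C | intermediate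
19 | 1,1-diethoxyethene (ketene diethyl acetal) | C=C(OCC)OCC | starting material
20 | O-aryl oxocarbenium ion from 18 (cation, paired with the chiral anion) | CC(C)=CC[C@H](Cc1c([O+]=Cc2ccc(O[Si](C)(C)C(C)(C)C)cc2O[Si](C)(C)C(C)(C)C)cc(OCOC)cc1OCOC)[C@H](C)CO[Si](C)(C)C(C)(C)C | intermediate
21 | diethoxycarbenium adduct, (S) at the new O-bearing benzylic carbon (cation) | CC(C)=CC[C@H](Cc1c(O[C@H](c2ccc(O[Si](C)(C)C(C)(C)C)cc2O[Si](C)(C)C(C)(C)C)CC(OCC)=[O+]CC)cc(OCOC)cc1OCOC)[C@H](C)CO[Si](C)(C)C(C)(C)C | intermediate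
22 | (2S)-4,4-diethoxy ketal of 23 | CC(C)=CC[C@H](Cc1c(OCOC)cc(OCOC)c2c1O[C@H](c1ccc(O[Si](C)(C)C(C)(C)C)cc1O[Si](C)(C)C(C)(C)C)CC2(OCC)OCC)[C@H](C)CO[Si](C)(C)C(C)(C)C | intermediate
23 | (2S)-2-(2,4-bis{[tert-butyl(dimethyl)silyl]oxy}phenyl)-8-{(2R)-2-[(2S)-1-{[tert-butyl(dimethyl)silyl]oxy}propan-2-yl]-5-methylhex-4-en-1-yl}-5,7-bis(methoxymethoxy)-2,3-dihydro-4H-chromen-4-one | CC(C)=CC[C@H](Cc1c(OCOC)cc(OCOC)c2c1O[C@H](c1ccc(O[Si](C)(C)C(C)(C)C)cc1O[Si](C)(C)C(C)(C)C)CC2=O)[C@H](C)CO[Si](C)(C)C(C)(C)C | intermediate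
24 | (2S)-2-(2,4-dihydroxyphenyl)-5,7-dihydroxy-8-{(2R)-2-[(2S)-1-hydroxypropan-2-yl]-5-methylhex-4-en-1-yl}-2,3-dihydro-4H-chromen-4-one | CC(C)=CC[C@H](Cc1c(O)cc(O)c2c1O[C@H](c1ccc(O)cc1O)CC2=O)[C@H](C)CO | target

Total step count: 10. Longest linear sequence: 8 steps (1, 3, 4, 5, 6, 8, 9, 10).

Steps most likely to fail

Step 9 (proposed new method). What may go wrong: poor facial selectivity in the addition to the ion pair, cationic oligomerisation of the ketene acetal by the acid, or dealkylation of the diethoxycarbenium ion before ring closure. The fallback sets out from 15 and 13 and comes back at 23, making the two bonds one after the other with known reactions. A Mukaiyama acetate aldol reaction of 15 with 1-ethoxy-1-(trimethylsilyloxy)ethene under a chiral Ti(OiPr)4/BINOL catalyst (enantiomer chosen for 3R) should give the silyl ether ethyl (3R)-3-(2,4-bis{[tert-butyl(dimethyl)silyl]oxy}phenyl)-3-(trimethylsilyloxy)propanoate F1, and mild acid (citric acid, MeOH) should free the alcohol ethyl (3R)-3-(2,4-bis{[tert-butyl(dimethyl)silyl]oxy}phenyl)-3-hydroxypropanoate F2. Mitsunobu etherification of phenol 13 with F2 (PPh3, DIAD, toluene, −20 °C) should form O1–C2 with inversion and give the ethyl (3S)-3-aryl-3-(aryloxy)propanoate F3. Me3SnOH (1,2-dichloroethane, 70 °C) should cleave the ester without β-elimination to the (3S)-3-aryl-3-(aryloxy)propanoic acid F4. With 1-chloro-N,N,2-trimethylprop-1-en-1-amine this gives the acid chloride F5, which should close onto C4a by intramolecular Friedel–Crafts acylation (SnCl4, CH2Cl2, −78 °C) to give 23.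

Step 8. What may go wrong: incomplete addition of pivaloyl chloride to the electron-rich aldehyde, C-alkylation of the ambident phenoxide by the easily ionised chloride, or silyl transfer from the aryl silyl ethers to the phenoxide. The fallback sets out from 15 and 13 and comes back at 18, building the O1–C2 bond at the ether level and raising it to the acetal by oxidation. NaBH4 reduction of 15 gives (2,4-bis{[tert-butyl(dimethyl)silyl]oxy}phenyl)methanol F6. Mitsunobu etherification with 13 (PPh3, DIAD) should give the aryl benzyl ether F7. DDQ with pivalic acid and 2,6-dichloropyridine (4 Å sieves, CH2Cl2) should abstract hydride from the O-benzylic CH2 and the cation should be captured by pivalate to give 18. The side-chain benzylic CH2 on ring A is flanked by two ortho substituents and cannot reach the planar cation, so it should be left alone.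

Step 10. What may go wrong: acid-induced ionisation of the C2–O1 bond next to the 2',4'-dioxygenated ring (epimerisation at C2), or hydration of the prenyl alkene during the acid treatment. The fallback sets out from 23 and comes back at 24 without Brønsted-acid solvolysis. TMSOTf with 2,2'-bipyridyl (CH2Cl2, 0 °C) should exchange the two aryl MOM groups for trimethylsilyl groups and give the (2S)-5,7-bis(trimethylsilyloxy) analogue of 23 F8. HF·pyridine buffered with pyridine (THF, 0 °C) should then remove all five silyl groups to give 24.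

Further compounds
F1 | step 9 | ethyl (3R)-3-(2,4-bis{[tert-butyl(dimethyl)silyl]oxy}phenyl)-3-(trimethylsilyloxy)propanoate | CCOC(=O)C[C@@H](O[Si](C)(C)C)c1ccc(O[Si](C)(C)C(C)(C)C)cc1O[Si](C)(C)C(C)(C)C
F2 | step 9 | ethyl (3R)-3-(2,4-bis{[tert-butyl(dimethyl)silyl]oxy}phenyl)-3-hydroxypropanoate | CCOC(=O)C[C@@H](O)c1ccc(O[Si](C)(C)C(C)(C)C)cc1O[Si](C)(C)C(C)(C)C
F3 | step 9 | ethyl (3S)-3-(2,4-bis{[tert-butyl(dimethyl)silyl]oxy}phenyl)-3-(aryloxy)propanoate, aryloxy = phenoxy residue of 13 | CC(C)=CC[C@H](Cc1c(O[C@H](c2ccc(O[Si](C)(C)C(C)(C)C)cc2O[Si](C)(C)C(C)(C)C)CC(=O)OCC)cc(OCOC)cc1OCOC)[C@H](C)CO[Si](C)(C)C(C)(C)C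
F4 | step 9 | (3S)-3-(2,4-bis{[tert-butyl(dimethyl)silyl]oxy}phenyl)-3-(aryloxy)propanoic acid | CC(C)=CC[C@H](Cc1c(O[C@H](c2ccc(O[Si](C)(C)C(C)(C)C)cc2O[Si](C)(C)C(C)(C)C)CC(=O)O)cc(OCOC)cc1OCOC)[C@H](C)CO[Si](C)(C)C(C)(C)C
F5 | step 9 | (3S)-3-(2,4-bis{[tert-butyl(dimethyl)silyl]oxy}phenyl)-3-(aryloxy)propanoyl chloride | CC(C)=CC[C@H](Cc1c(O[C@H](c2ccc(O[Si](C)(C)C(C)(C)C)cc2O[Si](C)(C)C(C)(C)C)CC(=O)Cl)cc(OCOC)cc1OCOC)[C@H](C)CO[Si](C)(C)C(C)(C)C
F6 | step 8 | (2,4-bis{[tert-butyl(dimethyl)silyl]oxy}phenyl)methanol | OCc1ccc(O[Si](C)(C)C(C)(C)C)cc1O[Si](C)(C)C(C)(C)C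
F7 | step 8 | aryl 2,4-bis{[tert-butyl(dimethyl)silyl]oxy}benzyl ether of phenol 13 | CC(C)=CC[C@H](Cc1c(OCc2ccc(O[Si](C)(C)C(C)(C)C)cc2O[Si](C)(C)C(C)(C)C)cc(OCOC)cc1OCOC)[C@H](C)CO[Si](C)(C)C(C)(C)C
F8 | step 10 | (2S)-5,7-bis(trimethylsilyloxy) analogue of 23 | CC(C)=CC[C@H](Cc1c(O[Si](C)(C)C)cc(O[Si](C)(C)C)c2c1O[C@H](c1ccc(O[Si](C)(C)C(C)(C)C)cc1O[Si](C)(C)C(C)(C)C)CC2=O)[C@H](C)CO[Si](C)(C)C(C)(C)C
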